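## Retrosynthetic overview

1. Numbering: C1 ketone; C2=C3 furanone olefin (C3 on the ring oxygen); C4 CHMe; C5 CHOH; C6 CH–O-methacrylate; C7/C8 lactone fusion (C8 on O); C9 CH2; C10 quaternary C–Me on the ring oxygen; C11=C13 methylene; C12 lactone C=O. Ring A is the 3(2H)-furanone, ring B the ten-membered carbocycle C1–C10, ring C the lactone.
2. The strategy rests on C7: it carries lactone carbon C11 and sits between two oxygen-bearing carbons, C8 (lactone O) and C6 (ester O). C7–C11 and C6–O are therefore disconnected together: a C11 vinyl radical tethered through O8 adds to C7 of a Z-C6=C7 olefin in ring B and the C6 radical is trapped by TEMPO. Ring C forms as a 3-methylenetetrahydrofuran, and C12 is oxidised to the lactone afterwards.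
3. Ring B: ring-closing metathesis at C6=C7 between vinyl carbinols at C5 and C8 on the preformed furanone.
4. Ring A: C1–C2 acetylide addition of alkyne 19 (C2–C6; C4 and C5 from an Evans syn aldol) to lactone 10 (C1, C7–C10; C10 from (R)-citramalic acid, C8 by Noyori transfer hydrogenation), then amine-mediated furanone closure (O–C3).
5. Order of ring formation: A, then B, then C.

Key step: step 18

Remark: the haloallyl ether is used as the iodide, because halogen abstraction by Bu3Sn• must compete with capture of Bu3Sn• by TEMPO and a vinyl bromide should lose that competition. C5–O is carried as a TBS ether so that it survives the aqueous acetic acid of steps 13 and 19.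

Remark: adduct 21 is drawn as the open γ-hydroxy ynone. It may sit partly as the ring-closed lactol (C8–O on C1); both forms should converge in step 13.

## Route

Step 1
Reactants: 1 (R)-citramalic acid
Product: 2 (R)-2-(2,2,4-trimethyl-5-oxo-1,3-dioxolan-4-yl)acetic acid
Conditions: Me2C(OMe)2, TsOH·H2O (cat.), rt
Reagents that add atoms: 2,2-dimethoxypropane, COC(C)(C)OC
Why: Acid-catalysed acetal exchange ties the α-hydroxy acid up as the five-membered dioxolanone and leaves the CH2CO2H arm (future C8) free, without touching the C10 stereocentre.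

Step 2
Reactants: 2 (R)-2-(2,2,4-trimethyl-5-oxo-1,3-dioxolan-4-yl)acetic acid; 3 ethynyltrimethylsilane
Product: 5 (R)-2,2,5-trimethyl-5-[2-oxo-4-(trimethylsilyl)but-3-yn-1-yl]-1,3-dioxolan-4-one, via acid chloride 4 (not isolated)
Conditions: (COCl)2, DMF (cat.), CH2Cl2, 0 °C → rt; then 3, PdCl2(PPh3)2 (2 mol %), CuI (4 mol %), Et3N (1.2 equiv), THF, rt
Reagents that add atoms: ethynyltrimethylsilane, C#C[Si](C)(C)C; oxalyl chloride, O=C(Cl)C(=O)Cl (chlorine of 4 only)
Why: Acid chloride formation followed by acyl Sonogashira coupling should give the silyl ynone, the dioxolanone ester being inert to the copper acetylide.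

Step 3
Reactants: 5 (R)-2,2,5-trimethyl-5-[2-oxo-4-(trimethylsilyl)but-3-yn-1-yl]-1,3-dioxolan-4-one
Product: 7 (3R,5S)-3-hydroxy-3-methyl-5-[(trimethylsilyl)ethynyl]dihydrofuran-2(3H)-one, via propargylic alcohol 6 (not isolated)
Conditions: Ru[(S,S)-TsDPEN](p-cymene) (2 mol %), iPrOH, rt; then TsOH·H2O (cat.), CH2Cl2, rt
Reagents that add atoms: none
Why: Noyori asymmetric transfer hydrogenation of the alkynyl ketone is catalyst-controlled, the (S,S)-ligand giving the (S)-carbinol at C8, and acid-catalysed translactonisation then expels acetone to close the γ-lactone.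

Step 4
Reactants: 7 (3R,5S)-3-hydroxy-3-methyl-5-[(trimethylsilyl)ethynyl]dihydrofuran-2(3H)-one
Product: 8 (3R,5S)-5-ethynyl-3-hydroxy-3-methyldihydrofuran-2(3H)-one
Conditions: TBAF, AcOH, THF, 0 °C
Reagents that add atoms: none
Why: Buffered fluoride protodesilylation of the alkynylsilane should leave the lactone intact.

Step 5
Reactants: 8 (3R,5S)-5-ethynyl-3-hydroxy-3-methyldihydrofuran-2(3H)-one
Product: 9 (3R,5S)-3-hydroxy-3-methyl-5-vinyldihydrofuran-2(3H)-one
Conditions: H2 (1 atm), Lindlar catalyst (Pd on CaCO3 poisoned with Pb(OAc)2), quinoline, EtOAc, rt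
Reagents that add atoms: none
Why: Lindlar semihydrogenation stops at the terminal alkene (C7) and does not cleave the allylic C8–O bond.

Step 6
Reactants: 9 (3R,5S)-3-hydroxy-3-methyl-5-vinyldihydrofuran-2(3H)-one
Product: 10 (3R,5S)-3-methyl-3-[(trimethylsilyl)oxy]-5-vinyldihydrofuran-2(3H)-one
Conditions: TMSOTf, Et3N, CH2Cl2, −78 → 0 °C
Reagents that add atoms: trimethylsilyl triflate, C[Si](C)(C)OS(=O)(=O)C(F)(F)F
Why: Silylation of the tertiary alcohol with the silyl triflate masks the C10 hydroxyl for the acetylide addition, and the lactone has no α-hydrogen to enolise.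

Step 7
Reactants: 11 (S)-4-benzyl-3-propionyloxazolidin-2-one; 12 acrolein
Product: 14 (S)-4-benzyl-3-[(2S,3R)-3-hydroxy-2-methylpent-4-enoyl]oxazolidin-2-one, via boron enolate 13 (not isolated)
Conditions: Bu2BOTf, iPr2NEt, CH2Cl2, 0 °C; 12, −78 → 0 °C; then pH 7 buffer, MeOH, H2O2
Reagents that add atoms: acrolein, C=CC=O; dibutylboron triflate, CCCCB(CCCC)OS(=O)(=O)C(F)(F)F (boron of 13 only)
Why: Evans syn aldol, in which the Z boron enolate reacts through a Zimmerman–Traxler chair on the face away from the benzyl group and sets C4 (2S) and C5 (3R).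

Step 8
Reactants: 14 (S)-4-benzyl-3-[(2S,3R)-3-hydroxy-2-methylpent-4-enoyl]oxazolidin-2-one
Product: 15 (2S,3R)-3-hydroxy-N-methoxy-N,2-dimethylpent-4-enamide
Conditions: MeNH(OMe)·HCl, AlMe3, CH2Cl2, −20 → 0 °C
Reagents that add atoms: N,O-dimethylhydroxylamine hydrochloride, CNOC.Cl
Why: Weinreb transamidation with the aluminium amide attacks the exocyclic imide carbonyl, helped by the free β-hydroxyl, and releases the auxiliary.

Step 9
Reactants: 15 (2S,3R)-3-hydroxy-N-methoxy-N,2-dimethylpent-4-enamide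
Product: 16 (2S,3R)-3-[(tert-butyldimethylsilyl)oxy]-N-methoxy-N,2-dimethylpent-4-enamide
Conditions: TBSOTf, 2,6-lutidine, CH2Cl2, 0 °C
Reagents that add atoms: tert-butyldimethylsilyl triflate, CC(C)(C)[Si](C)(C)OS(=O)(=O)C(F)(F)F
Why: Silyl ether formation at the secondary allylic alcohol with the triflate and a hindered base.

Step 10
Reactants: 16 (2S,3R)-3-[(tert-butyldimethylsilyl)oxy]-N-methoxy-N,2-dimethylpent-4-enamide
Product: 17 (2S,3R)-3-[(tert-butyldimethylsilyl)oxy]-2-methylpent-4-enal
Conditions: DIBAL-H, THF, −78 °C; aqueous work-up, used at once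
Reagents that add atoms: none
Why: DIBAL reduction of a Weinreb amide stops at the aldehyde through the chelated tetrahedral intermediate, and immediate use protects the α-stereocentre (C4) from epimerisation.

Step 11
Reactants: 17 (2S,3R)-3-[(tert-butyldimethylsilyl)oxy]-2-methylpent-4-enal; 18 dimethyl (1-diazo-2-oxopropyl)phosphonate
Product: 19 tert-butyldimethyl{[(3R,4R)-4-methylhex-1-en-5-yn-3-yl]oxy}silane
Conditions: K2CO3, MeOH, 0 °C → rt
Reagents that add atoms: dimethyl (1-diazo-2-oxopropyl)phosphonate, CC(=O)C(=[N+]=[N-])P(=O)(OC)OC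
Why: Seyferth–Gilbert homologation with the Ohira–Bestmann reagent turns the aldehyde into the terminal alkyne (C2≡C3) under base mild enough to keep the α-methyl stereocentre.

Step 12
Reactants: 19 tert-butyldimethyl{[(3R,4R)-4-methylhex-1-en-5-yn-3-yl]oxy}silane; 10 (3R,5S)-3-methyl-3-[(trimethylsilyl)oxy]-5-vinyldihydrofuran-2(3H)-one
Product: 21 (3S,5R,9R,10R)-10-[(tert-butyldimethylsilyl)oxy]-3-hydroxy-5,9-dimethyl-5-[(trimethylsilyl)oxy]dodeca-1,11-dien-7-yn-6-one, via lithium acetylide 20 (not isolated)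
Conditions: n-BuLi, THF, −78 °C; then 10, −78 → −50 °C; AcOH quench
Reagents that add atoms: n-butyllithium, [Li]CCCC (lithium of 20 only)
Why: Acetylide addition to a non-enolisable lactone stops at the tetrahedral lactolate at low temperature, so a single addition should give the γ-hydroxy ynone (C1–C2 bond) on protonation.

Step 13
Reactants: 21 (3S,5R,9R,10R)-10-[(tert-butyldimethylsilyl)oxy]-3-hydroxy-5,9-dimethyl-5-[(trimethylsilyl)oxy]dodeca-1,11-dien-7-yn-6-one
Product: 23 (R)-5-[(2S,3R)-3-[(tert-butyldimethylsilyl)oxy]pent-4-en-2-yl]-2-[(S)-2-hydroxybut-3-en-1-yl]-2-methylfuran-3(2H)-one, via enaminone 22 (not isolated)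
Conditions: Et2NH, EtOH, rt; then AcOH–THF–H2O (3:1:1), rt
Reagents that add atoms: diethylamine, CCNCC (in 22 only)
Why: Amine-mediated 3(2H)-furanone synthesis, in which conjugate addition of Et2NH gives the vinylogous amide and aqueous acid then removes the tertiary TMS ether and lets the C10 hydroxyl add to C3 with loss of Et2NH, the secondary TBS ether surviving.

Step 14
Reactants: 23 (R)-5-[(2S,3R)-3-[(tert-butyldimethylsilyl)oxy]pent-4-en-2-yl]-2-[(S)-2-hydroxybut-3-en-1-yl]-2-methylfuran-3(2H)-one
Product: 24 (2S,3R,4Z,6S,8R)-3-[(tert-butyldimethylsilyl)oxy]-6-hydroxy-2,8-dimethyl-11-oxabicyclo[6.2.1]undeca-1(10),4-dien-9-one (macrocyclic alcohol: C8–OH, C5–OTBS, Z-C6=C7)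
Conditions: second-generation Hoveyda–Grubbs catalyst RuCl2(H2IMes)(=CH-C6H4-2-OiPr) (10 mol %), toluene (1 mM), 80 °C
Reagents that add atoms: none
Why: Ring-closing metathesis driven by loss of ethene, in which the furanone holds the C4 and C9 arms in a 1,3-relationship across the ring oxygen and the bridged nine-membered oxacycle can accommodate only the Z olefin.

Step 15
Reactants: 25 propargyl alcohol
Product: 26 2-iodoprop-2-en-1-ol
Conditions: NaI, TMSCl, H2O, MeCN, rt
Reagents that add atoms: sodium iodide, [Na+].[I-]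
Why: Markovnikov hydroiodination of the terminal alkyne by HI generated in the flask.

Step 16
Reactants: 26 2-iodoprop-2-en-1-ol
Product: 27 3-bromo-2-iodoprop-1-ene
Conditions: PBr3, Et2O, 0 °C
Reagents that add atoms: phosphorus tribromide, BrP(Br)Br
Why: SN2 conversion of the primary allylic alcohol into the bromide.

Step 17
Reactants: 24 macrocyclic alcohol; 27 3-bromo-2-iodoprop-1-ene
Product: 28 2-iodoallyl ether of 24 (C8–O–CH2–C(I)=CH2; key-step precursor)
Conditions: NaH, THF, 0 °C; then 27, Bu4NI (cat.), 0 °C → rt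
Reagents that add atoms: 3-bromo-2-iodoprop-1-ene, C=C(I)CBr
Why: Williamson etherification of the C8 alkoxide with the allylic bromide, the C4 hydrogen of the bridged furanone lying near the plane of the vinylogous ester and so being poorly placed for removal by the alkoxide.

Step 18
Reactants: 28 2-iodoallyl ether; 29 TEMPO
Product: 30 C6 TEMPO ether of the trans-fused 3-methylenetetrahydrofuran (ring O8–C12H2–C11(=C13H2)–C7–C8), C5–OTBS
Conditions: Bu3SnH (5 equiv) and TEMPO (6 equiv), each added in portions over 2 h, benzene (0.02 M), 70 °C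
Reagents that add atoms: TEMPO, CC1(C)CCCC(C)(C)N1[O]
Why: Proposed new method: Bu3Sn• (formed from Bu3SnH and TEMPO) abstracts iodine from 28 to give the C11 σ-vinyl radical, which adds 5-exo-trig to C7 of the ring Z-olefin through the C8–O–C12 tether (C7–C11 bond, methylenetetrahydrofuran ring), and the secondary C6 radical is captured by TEMPO (C6–O bond) before it can be reduced or rearrange by 3-exo attack on the new exocyclic olefin to the six-membered isomer. The closest known reaction types are the tin hydride cyclisation of 2-haloallyl ethers to 3-methylenetetrahydrofurans and the Bu3SnH/TEMPO 5-exo cyclisation–nitroxide trap of aryl iodides, and their combination for a vinyl radical across a medium-ring olefin is untested. C7 is set by the tether: allylic 1,3-strain keeps H8 in the plane of the Z-olefin, so O8 and C9 lie on opposite faces and the radical held by O8 reaches only the C7 face anti to C9, which makes the new five-membered ring trans-fused (7R). C6 is set by approach of the bulky nitroxide anti to both flanking substituents, the new C7–C11 bond and the C5 silyloxy group, which lie on the same ring face (6S). The step needs 5-exo rather than 6-endo closure, secured by the three-atom tether, and ring closure ahead of nitroxide capture of the vinyl radical, for which the iodide (fast halogen abstraction) and a low stationary TEMPO concentration are chosen.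

Step 19
Reactants: 30 C6 TEMPO ether
Product: 31 C6 alcohol of the methylenetetrahydrofuran (C5–OTBS)
Conditions: Zn dust, AcOH–THF–H2O (3:1:1), 50 °C
Reagents that add atoms: none
Why: Reductive N–O cleavage of the alkoxyamine by zinc in acetic acid frees the C6 alcohol with retention, and the vinylogous ester, allyl ether and TBS ether should not be reduced or cleaved at this temperature.

Step 20
Reactants: 31 C6 alcohol; 32 methacrylic anhydride
Product: 33 C6 methacrylate of the methylenetetrahydrofuran (C5–OTBS)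
Conditions: Et3N, DMAP, CH2Cl2, rt
Reagents that add atoms: methacrylic anhydride, C=C(C)C(=O)OC(=O)C(C)=C
Why: DMAP-catalysed acyl transfer to the only free hydroxyl.

Step 21
Reactants: 33 C6 methacrylate
Product: 34 5-O-TBS ether of the target (α-methylene-γ-lactone)
Conditions: CrO3, 3,5-dimethylpyrazole, CH2Cl2, −20 °C
Reagents that add atoms: chromium trioxide, O=[Cr](=O)=O
Why: Chromium trioxide–dimethylpyrazole allylic oxidation of the C12 methylene, which is both allylic and α to the ring oxygen, as in the known conversion of 3-methylenetetrahydrofurans into α-methylene-γ-butyrolactones.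

Step 22
Reactants: 34 5-O-TBS ether of the target
Product: 35 CNP0195404.1 (target)
Conditions: HF·pyridine, pyridine, THF, 0 °C → rt
Reagents that add atoms: none
Why: Desilylation under acidic fluoride conditions avoids base, so acyl migration from O6 to O5 and conjugate addition to the two acrylate units should not occur.

## Compound list

1 | (R)-citramalic acid | C[C@@](O)(CC(=O)O)C(=O)O | starting material
2 | (R)-2-(2,2,4-trimethyl-5-oxo-1,3-dioxolan-4-yl)acetic acid | CC1(C)OC(=O)[C@@](C)(CC(=O)O)O1 | intermediate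
3 | ethynyltrimethylsilane | C#C[Si](C)(C)C | starting material
4 | (R)-2-(2,2,4-trimethyl-5-oxo-1,3-dioxolan-4-yl)acetyl chloride | CC1(C)OC(=O)[C@@](C)(CC(=O)Cl)O1 | intermediate
5 | (R)-2,2,5-trimethyl-5-[2-oxo-4-(trimethylsilyl)but-3-yn-1-yl]-1,3-dioxolan-4-one | CC1(C)OC(=O)[C@@](C)(CC(=O)C#C[Si](C)(C)C)O1 | intermediate
6 | (R)-5-[(S)-2-hydroxy-4-(trimethylsilyl)but-3-yn-1-yl]-2,2,5-trimethyl-1,3-dioxolan-4-one | CC1(C)OC(=O)[C@@](C)(C[C@H](O)C#C[Si](C)(C)C)O1 | intermediate
7 | (3R,5S)-3-hydroxy-3-methyl-5-[(trimethylsilyl)ethynyl]dihydrofuran-2(3H)-one | C[Si](C)(C)C#C[C@@H]1C[C@@](C)(O)C(=O)O1 | intermediate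
8 | (3R,5S)-5-ethynyl-3-hydroxy-3-methyldihydrofuran-2(3H)-one | C#C[C@@H]1C[C@@](C)(O)C(=O)O1 | intermediate
9 | (3R,5S)-3-hydroxy-3-methyl-5-vinyldihydrofuran-2(3H)-one | C=C[C@@H]1C[C@@](C)(O)C(=O)O1 | intermediate
10 | (3R,5S)-3-methyl-3-[(trimethylsilyl)oxy]-5-vinyldihydrofuran-2(3H)-one | C=C[C@@H]1C[C@@](C)(O[Si](C)(C)C)C(=O)O1 | intermediate
11 | (S)-4-benzyl-3-propionyloxazolidin-2-one | CCC(=O)N1[C@@H](Cc2ccccc2)COC1=O | starting material
12 | acrolein | C=CC=O | starting material
13 | dibutylboron (Z)-enolate of 11 | C/C=C(\OB(CCCC)CCCC)N1[C@@H](Cc2ccccc2)COC1=O | intermediate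
14 | (S)-4-benzyl-3-[(2S,3R)-3-hydroxy-2-methylpent-4-enoyl]oxazolidin-2-one | O=C1OC[C@H](Cc2ccccc2)N1C(=O)[C@@H](C)[C@H](O)C=C | intermediate
15 | (2S,3R)-3-hydroxy-N-methoxy-N,2-dimethylpent-4-enamide | CON(C)C(=O)[C@@H](C)[C@H](O)C=C | intermediate
16 | (2S,3R)-3-[(tert-butyldimethylsilyl)oxy]-N-methoxy-N,2-dimethylpent-4-enamide | CON(C)C(=O)[C@@H](C)[C@H](O[Si](C)(C)C(C)(C)C)C=C | intermediate
17 | (2S,3R)-3-[(tert-butyldimethylsilyl)oxy]-2-methylpent-4-enal | O=C[C@@H](C)[C@H](O[Si](C)(C)C(C)(C)C)C=C | intermediate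
18 | dimethyl (1-diazo-2-oxopropyl)phosphonate | CC(=O)C(=[N+]=[N-])P(=O)(OC)OC | starting material
19 | tert-butyldimethyl{[(3R,4R)-4-methylhex-1-en-5-yn-3-yl]oxy}silane | C#C[C@@H](C)[C@H](O[Si](C)(C)C(C)(C)C)C=C | intermediate
20 | lithium acetylide of 19 | [Li]C#C[C@@H](C)[C@H](O[Si](C)(C)C(C)(C)C)C=C | intermediate
21 | (3S,5R,9R,10R)-10-[(tert-butyldimethylsilyl)oxy]-3-hydroxy-5,9-dimethyl-5-[(trimethylsilyl)oxy]dodeca-1,11-dien-7-yn-6-one | C=C[C@@H](O)C[C@@](C)(O[Si](C)(C)C)C(=O)C#C[C@@H](C)[C@H](O[Si](C)(C)C(C)(C)C)C=C | intermediate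
22 | (E)-β-diethylamino enone from 21 (Et2N on C3, C10–OTMS retained) | C=C[C@@H](O)C[C@@](C)(O[Si](C)(C)C)C(=O)/C=C(/N(CC)CC)[C@@H](C)[C@H](O[Si](C)(C)C(C)(C)C)C=C | intermediate
23 | (R)-5-[(2S,3R)-3-[(tert-butyldimethylsilyl)oxy]pent-4-en-2-yl]-2-[(S)-2-hydroxybut-3-en-1-yl]-2-methylfuran-3(2H)-one | C=C[C@@H](O)C[C@@]1(C)OC(=CC1=O)[C@@H](C)[C@H](O[Si](C)(C)C(C)(C)C)C=C | intermediate
24 | (2S,3R,4Z,6S,8R)-3-[(tert-butyldimethylsilyl)oxy]-6-hydroxy-2,8-dimethyl-11-oxabicyclo[6.2.1]undeca-1(10),4-dien-9-one | O[C@H]1C[C@@]2(C)OC(=CC2=O)[C@@H](C)[C@H](O[Si](C)(C)C(C)(C)C)/C=C\1 | intermediate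
25 | propargyl alcohol | C#CCO | starting material
26 | 2-iodoprop-2-en-1-ol | C=C(I)CO | intermediate
27 | 3-bromo-2-iodoprop-1-ene | C=C(I)CBr | intermediate
28 | 2-iodoallyl ether of 24 at O8 (key-step precursor) | C=C(I)CO[C@H]1C[C@@]2(C)OC(=CC2=O)[C@@H](C)[C@H](O[Si](C)(C)C(C)(C)C)/C=C\1 | intermediate
29 | TEMPO | CC1(C)CCCC(C)(C)N1[O] | starting material
30 | C6 TEMPO ether of the trans-fused 3-methylenetetrahydrofuran, C5–OTBS (key-step product) | CC1(C)CCCC(C)(C)N1O[C@@H]2[C@@H](O[Si](C)(C)C(C)(C)C)[C@H](C)C3=CC(=O)[C@@](C)(C[C@@H]4OCC(=C)[C@@H]24)O3 | intermediate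
31 | C6 alcohol of the methylenetetrahydrofuran, C5–OTBS | O[C@@H]1[C@@H](O[Si](C)(C)C(C)(C)C)[C@H](C)C2=CC(=O)[C@@](C)(C[C@@H]3OCC(=C)[C@@H]13)O2 | intermediate
32 | methacrylic anhydride | C=C(C)C(=O)OC(=O)C(C)=C | starting material
33 | C6 methacrylate of the methylenetetrahydrofuran, C5–OTBS | C=C(C)C(=O)O[C@@H]1[C@@H](O[Si](C)(C)C(C)(C)C)[C@H](C)C2=CC(=O)[C@@](C)(C[C@@H]3OCC(=C)[C@@H]13)O2 | intermediate
34 | 5-O-TBS ether of the target | C=C(C)C(=O)O[C@@H]1[C@@H](O[Si](C)(C)C(C)(C)C)[C@H](C)C2=CC(=O)[C@@](C)(C[C@@H]3OC(=O)C(=C)[C@@H]13)O2 | intermediate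
35 | CNP0195404.1 | C=C(C)C(=O)O[C@@H]1[C@@H](O)[C@H](C)C2=CC(=O)[C@@](C)(C[C@@H]3OC(=O)C(=C)[C@@H]13)O2 | target

## Step count and risks

Total step count: 22. Longest linear sequence: 15 steps (steps 1–6, 12–14, 17–22).

**Step 18 (bears the label "Proposed new method:").** The vinyl radical may be captured by the nitroxide or reduced by tin hydride before it closes the ring. Closure may take place on the C7 face syn to C9 (cis fusion), or the nitroxide may approach C6 from the wrong face. The fallback uses known chemistry, sets out from 24 and comes back at 31. Hydroxyl-directed epoxidation of 24 (VO(acac)2, t-BuOOH, CH2Cl2, 0 °C) should give the cis-epoxy alcohol F1, with the oxygen delivered to the C6=C7 face on the side of the C8 hydroxyl and away from the C5 silyloxy group; this epoxide oxygen becomes O6. Propargylation without strong base (propargyl bromide, Ag2O, CH2Cl2), to avoid Payne rearrangement, gives the epoxy propargyl ether F2. Cp2TiCl (from Cp2TiCl2 and Zn dust, THF, rt; trivalent titanium) then opens the epoxide homolytically at C7. The C7 radical closes 5-exo-dig on the propargyl ether anti to the C6 titanoxy group, and reduction of the vinyl radical and acidic work-up give 31 directly. This is the established titanocene epoxide-opening radical cyclisation used for α-methylene-γ-butyrolactones.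

**Step 14.** Intermolecular metathesis (oligomers) may outrun closure of the strained bridged nine-membered ring, and ruthenium hydrides may isomerise the free allylic alcohol. The fallback closes the carbocycle before the oxygen bridge; it sets out from 22 and comes back at 24. Enaminone 22 is isolated by leaving out the acid stage of step 13 and is submitted to ring-closing metathesis (same catalyst, toluene, 1 mM, 80 °C). Its E vinylogous amide holds C1 and C4 cis, so the product is the monocyclic ten-membered macrocyclic enaminone F3 with two cis olefin units. Aqueous acetic acid (AcOH–THF–H2O, rt) then removes the TMS ether, and the C10 hydroxyl adds across the ring to C3 with loss of Et2NH to give 24.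

**Step 21.** Chromium may attack the tertiary allylic C7–H or over-oxidise, or the hindered methylene may not convert. The fallback brings C12 in at the acetal oxidation level, which also replaces the basic etherification of step 17; it sets out from 24 and comes back at 34. Alcohol 24 with methoxyallene and N-iodosuccinimide (CH2Cl2, −40 °C) gives the mixed iodoacetal F4 (C8–O–CH(OMe)–C(I)=CH2). The Bu3SnH/TEMPO cascade of step 18 gives the 2-methoxy-3-methylenetetrahydrofuran TEMPO ether F5. Zn in AcOH–THF–H2O cleaves the N–O bond and hydrolyses the acetal to the hydroxy lactol F6. MnO2 (CH2Cl2) oxidises the allylic lactol alone to the hydroxy α-methylene lactone F7. Methacrylic anhydride, Et3N and DMAP then give 34.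

## Further compounds

F1 | step 18 | cis-6,7-epoxy alcohol from 24 (epoxide O syn to C8–OH, C5–OTBS) | O[C@H]1C[C@@]2(C)OC(=CC2=O)[C@@H](C)[C@H](O[Si](C)(C)C(C)(C)C)[C@H]3O[C@@H]13
F2 | step 18 | O8-propargyl ether of F1 | C#CCO[C@H]1C[C@@]2(C)OC(=CC2=O)[C@@H](C)[C@H](O[Si](C)(C)C(C)(C)C)[C@H]3O[C@@H]13
F3 | step 14 | macrocyclic enaminone (ten-membered carbocycle, Z-C6=C7, Et2N on C3, C10–OTMS, C8–OH) | O[C@H]1C[C@@](C)(O[Si](C)(C)C)C(=O)/C=C(/N(CC)CC)[C@@H](C)[C@H](O[Si](C)(C)C(C)(C)C)/C=C\1
F4 | step 21 | mixed iodoacetal of 24 (C8–O–CH(OMe)–C(I)=CH2, acetal epimers) | C=C(I)C(OC)O[C@H]1C[C@@]2(C)OC(=CC2=O)[C@@H](C)[C@H](O[Si](C)(C)C(C)(C)C)/C=C\1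
F5 | step 21 | C6 TEMPO ether of the 2-methoxy-3-methylenetetrahydrofuran (C12 methyl acetal) | CC1(C)CCCC(C)(C)N1O[C@@H]2[C@@H](O[Si](C)(C)C(C)(C)C)[C@H](C)C3=CC(=O)[C@@](C)(C[C@@H]4OC(OC)C(=C)[C@@H]24)O3
F6 | step 21 | C6 hydroxy C12 lactol | O[C@@H]1[C@@H](O[Si](C)(C)C(C)(C)C)[C@H](C)C2=CC(=O)[C@@](C)(C[C@@H]3OC(O)C(=C)[C@@H]13)O2
F7 | step 21 | C6 hydroxy α-methylene-γ-lactone (C5–OTBS) | O[C@@H]1[C@@H](O[Si](C)(C)C(C)(C)C)[C@H](C)C2=CC(=O)[C@@](C)(C[C@@H]3OC(=O)C(=C)[C@@H]13)O2
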